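**Retrosynthetic overview**
- The only strategic bond is the diaryl ether C–O bond. It is cut into an aryl donor, (3,5-dibromo-2-methoxyphenyl)boronic acid (ring B, both Br and the OMe already in place), and an oxygen donor, tetrabromo-o-benzoquinone (ring A, all four Br and both O in place).
- This C–O bond is made last by a proposed copper-catalysed, redox-neutral O-arylation in which the o-quinone is both oxidant and oxygen partner; the same step leaves the second oxygen as the free OH.
- The boronic acid comes from 2,4-dibromo-6-iodoanisole by selective I/Mg exchange and borylation; the iodide comes from 2,4-dibromophenol by ortho-iodination and O-methylation.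
- No ring is formed: both benzene rings are bought, and all six C–Br bonds are carried in from the starting materials.

Assumption: the target has no stereocentre and no stable chiral axis (the ether oxygen on ring B has an unsubstituted ortho position), so it is one achiral compound and no asymmetric step is needed; tetrabromo-o-benzoquinone is taken as commercially available.

**Route**

Step 1
Reactants: 1 2,4-dibromophenol
Product: 2 2,4-dibromo-6-iodophenol
Conditions: NIS (1.05 equiv), TsOH·H2O (10 mol%), MeCN, 0 °C to rt
Reagents that add atoms: N-iodosuccinimide, O=C1CCC(=O)N1I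
Why: Electrophilic aromatic iodination; OH directs ortho/para and C6 is the only free ortho/para position of 1, so iodine can enter only there.

Step 2
Reactants: 2 2,4-dibromo-6-iodophenol
Product: 3 1,5-dibromo-3-iodo-2-methoxybenzene
Conditions: MeI (1.5 equiv), K2CO3 (2 equiv), DMF, rt
Reagents that add atoms: iodomethane, CI
Why: Williamson ether synthesis; the acidic trihalophenol is fully deprotonated by K2CO3 and the phenoxide is methylated by SN2, while the aryl halides are inert.

Step 3
Reactants: 3 1,5-dibromo-3-iodo-2-methoxybenzene
Product: 6 (3,5-dibromo-2-methoxyphenyl)boronic acid, via arylmagnesium chloride 4 (not isolated), via chloromagnesium aryltrimethoxyborate 5 (not isolated)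
Conditions: iPrMgCl·LiCl (1.05 equiv), THF, −40 °C, 30 min; B(OMe)3 (2 equiv), −40 °C to rt; 1 M aq. HCl
Reagents that add atoms: trimethyl borate, COB(OC)OC; water, O
Why: Halogen–magnesium exchange followed by electrophilic borylation; C–I exchanges far faster than C–Br at −40 °C, Grignard reagent 4 has no ortho halogen (no aryne pathway), and acid hydrolysis of borate 5 gives the boronic acid.

Step 4
Reactants: 6 (3,5-dibromo-2-methoxyphenyl)boronic acid; 7 3,4,5,6-tetrabromocyclohexa-3,5-diene-1,2-dione (tetrabromo-o-benzoquinone)
Product: 9 3,4,5,6-tetrabromo-2-(3,5-dibromo-2-methoxyphenoxy)phenol, via aryl dihydrogen borate 8 (not isolated)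
Conditions: Cu(MeCN)4PF6 (10 mol%), 4,4'-di-tert-butyl-2,2'-bipyridine (12 mol%), 6 (1.5 equiv), 1,2-dichloroethane, N2, 30 °C, 7 (1.0 equiv) added over 4 h by syringe pump; then 1 M aq. HCl
Reagents that add atoms: none
Why: Proposed new method: a redox-neutral copper-catalysed O-arylation in which the o-quinone is at once the oxidant and the oxygen partner. Monovalent copper is oxidised by the strongly oxidising quinone 7 to a divalent copper semiquinonate in valence-tautomeric equilibrium with a trivalent copper catecholate. One catecholate oxygen binds the boron of 6 (Cu–O–B bridge) and passes the aryl group to copper. C–O reductive elimination from the aryl trivalent copper catecholate then forms the diaryl ether and returns monovalent copper. The second oxygen is left capped as borate 8, so only one oxygen can be arylated, and 8 is hydrolysed on work-up. All ring carbons of 7 carry Br, so C-arylation is blocked, and the C–Br bonds are inert to monovalent copper at 30 °C. The closest known reaction type is the Chan–Lam coupling of phenols with arylboronic acids (divalent copper with O2 as oxidant), together with the known oxidative addition of o-quinones to low-valent metals to give catecholates.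

**Compound list**

1 | 2,4-dibromophenol | Oc1ccc(Br)cc1Br | starting material
2 | 2,4-dibromo-6-iodophenol | Oc1c(I)cc(Br)cc1Br | intermediate
3 | 1,5-dibromo-3-iodo-2-methoxybenzene (2,4-dibromo-6-iodoanisole) | COc1c(I)cc(Br)cc1Br | intermediate
4 | (3,5-dibromo-2-methoxyphenyl)magnesium chloride, LiCl complex, formed in the flask | COc1c(Br)cc(Br)cc1[Mg]Cl | intermediate
5 | chloromagnesium (3,5-dibromo-2-methoxyphenyl)trimethoxyborate, formed in the flask | COc1c(Br)cc(Br)cc1[B-](OC)(OC)OC.[Mg+]Cl | intermediate
6 | (3,5-dibromo-2-methoxyphenyl)boronic acid | COc1c(Br)cc(Br)cc1B(O)O | intermediate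
7 | 3,4,5,6-tetrabromocyclohexa-3,5-diene-1,2-dione (tetrabromo-o-benzoquinone) | O=C1C(=O)C(Br)=C(Br)C(Br)=C1Br | starting material
8 | 2,3,4,5-tetrabromo-6-(3,5-dibromo-2-methoxyphenoxy)phenyl dihydrogen borate, formed in the flask | COc1c(Br)cc(Br)cc1Oc1c(OB(O)O)c(Br)c(Br)c(Br)c1Br | intermediate
9 | 3,4,5,6-tetrabromo-2-(3,5-dibromo-2-methoxyphenoxy)phenol | COc1c(Br)cc(Br)cc1Oc1c(O)c(Br)c(Br)c(Br)c1Br | target

**Summary**

Total step count: 4. Longest linear sequence: 4 steps (1 → 2 → 3 → 6 → 9); quinone 7 is bought.

**Steps most likely to fail and fallbacks**

Step 4 (proposed new C–O coupling). Risks: oxidative homocoupling or protodeboronation of 6, displacement of Br at C4/C5 of the quinone, and catalyst arrest as a divalent copper catecholate. The fallback uses known chemistry, the metal-free O-arylation of a phenol with a diaryliodonium salt. It sets out from 3 and 7 and comes back to the route at 9. Aryl iodide 3 is oxidised with mCPBA and TsOH·H2O in MeCN at 55 °C to (3,5-dibromo-2-methoxyphenyl)(hydroxy)(tosyloxy)-λ3-iodane F1. Without isolation this is treated with 1,3,5-trimethoxybenzene to give (3,5-dibromo-2-methoxyphenyl)(2,4,6-trimethoxyphenyl)iodonium 4-methylbenzenesulfonate F2, collected as a solid. Quinone 7 is reduced with aqueous Na2S2O4 in EtOAc to 3,4,5,6-tetrabromobenzene-1,2-diol F3. F3 (3 equiv, the excess is recovered) is converted to its mono-potassium salt with KOtBu (3 equiv) in THF at 0 °C and arylated with F2 (1 equiv) at rt to 40 °C. The trimethoxyphenyl group stays on iodine, the excess of diol suppresses double arylation, and acidic work-up gives 9.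

Step 3 (I/Mg exchange and borylation). Risks: competing Br/Mg exchange, quenching of the Grignard reagent, and loss of the boronic acid on isolation. The fallback replaces organomagnesium chemistry by palladium catalysis; it sets out from 3 and comes back at 6. Miyaura borylation of 3 with B2pin2, PdCl2(dppf) (3 mol%) and KOAc in 1,4-dioxane at 80 °C reacts selectively at the C–I bond and gives 2-(3,5-dibromo-2-methoxyphenyl)-4,4,5,5-tetramethyl-1,3,2-dioxaborolane F4. Oxidative cleavage of the pinacol ester with NaIO4 and NH4OAc in acetone/water at rt gives 6.

Step 1 (iodination of a deactivated phenol). Risks: stalling, or oxidative side reactions that carry unreacted 1 forward. The fallback avoids the iodide altogether; it sets out from 1 and comes back at Grignard reagent 4 in the flask of step 3. Bromination of 1 with Br2 (1.05 equiv) in AcOH at rt fills the last ortho position and gives 2,4,6-tribromophenol F5. Methylation with MeI and K2CO3 in DMF gives 1,3,5-tribromo-2-methoxybenzene F6. Br/Mg exchange with iPrMgCl·LiCl in THF at −20 °C takes place at a bromine ortho to the methoxy group (the two ortho positions are equivalent) and gives 4, which is borylated and hydrolysed to 6 as in step 3.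

**Further compounds**

F1 | step 4 | (3,5-dibromo-2-methoxyphenyl)(hydroxy)(tosyloxy)-λ3-iodane | COc1c(Br)cc(Br)cc1I(O)OS(=O)(=O)c1ccc(C)cc1
F2 | step 4 | (3,5-dibromo-2-methoxyphenyl)(2,4,6-trimethoxyphenyl)iodonium 4-methylbenzenesulfonate | COc1cc(OC)c([I+]c2cc(Br)cc(Br)c2OC)c(OC)c1.Cc1ccc(S(=O)(=O)[O-])cc1
F3 | step 4 | 3,4,5,6-tetrabromobenzene-1,2-diol | Oc1c(O)c(Br)c(Br)c(Br)c1Br
F4 | step 3 | 2-(3,5-dibromo-2-methoxyphenyl)-4,4,5,5-tetramethyl-1,3,2-dioxaborolane | COc1c(Br)cc(Br)cc1B1OC(C)(C)C(C)(C)O1
F5 | step 1 | 2,4,6-tribromophenol | Oc1c(Br)cc(Br)cc1Br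
F6 | step 1 | 1,3,5-tribromo-2-methoxybenzene | COc1c(Br)cc(Br)cc1Br
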